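**Drain ratio.** 0.234 mM of free catalyst is what the dimer balance leaves of 0.41 mM, and with it the drain ratio comes to 0.823. I define this ratio as the top pace of reagent take, with second catalyst wholly bound, over the forward pace of substrate opening, both at the charges. Reagent is the limiting reagent, at 0.800 equiv, so its balance is the one I write: reagent spent counts target once and over-reaction product twice, and open intermediate is what has opened, less target, over-reaction product and catalyst intermediate, which holds at most 0.500% of the substrate.

| setting | autumn | winter | spring | dawn |
|---|---|---|---|---|
| substrate | 0.050 M | 0.050 M (fed, over 32.0 min) | 0.050 M | 0.050 M |
| reagent | 0.0400 M | 0.0400 M | 0.0400 M (fed, over 32.0 min) | 0.0400 M |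
| free catalyst | 0.41 mM | 0.41 mM | 0.41 mM | 0.41 mM |
| second catalyst | 0.25 mM | 0.25 mM | 0.25 mM | 0.25 mM |
| time | 40 min | 40 min | 40 min |  |
| remark | everything together in a closed stirred flask, run for 40 min | a stirred flask in which substrate is dosed at a steady rate over 32.0 min without added volume, worked up at 40 min | a stirred flask in which reagent is dosed at a steady rate over 32.0 min without added volume, worked up at 40 min | a single well-mixed tank run continuously and read at steady state, 40 min in it on average |

- the set-up with the highest amount of open intermediate at the outlet or at the end, in percent of the substrate put in ("none" if the first two lie within 2 percentage points) (autumn / winter / spring / dawn / none)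
- amount of open intermediate at the outlet or at the end, in percent of the substrate put in, autumn
- amount of open intermediate at the outlet or at the end, in percent of the substrate put in, winter
- amount of open intermediate at the outlet or at the end, in percent of the substrate put in, spring
- amount of open intermediate at the outlet or at the end, in percent of the substrate put in, dawn

- a step written with two of one species runs at k times the square of its concentration and takes two of it each time
- the stated concentrations are those of everything mixed, before any reaction; amounts are the same in each set-up
- the feed brings no volume worth counting
- run time (autumn): 40 min

    substrate + free catalyst ⇌ free catalyst + open intermediate (K1 = 2.55, k1 = 1.11 L mol⁻¹ s⁻¹)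
    second catalyst + open intermediate ⇌ catalyst intermediate (K2 = 88.3 L mol⁻¹, k2 = 147 L mol⁻¹ s⁻¹)
    reagent + catalyst intermediate → second catalyst + target (k3 = 1.07 L mol⁻¹ s⁻¹)
    reagent + target → over-reaction product (k4 = 0.00292 L mol⁻¹ s⁻¹)
    2 free catalyst ⇌ resting dimer, settled at all times (K5 = 1600 L mol⁻¹)

**Two extremes.** Take autumn. If reagent took nothing, opening at 0.0156 min⁻¹ would relax toward its balance and give 41.7% open intermediate. If second catalyst stood wholly bound from the start, reagent would decay pseudo-first-order at 0.0161 min⁻¹. Counting forward opening, 46.4% opened less that take leaves 8.53%.

**Between them.** Second catalyst is half bound when c(open intermediate) equals the inverse of its binding constant, 11.3 mM. That is 22.7% of the substrate, which lies inside the bracket. At half the top pace, my autumn figure is 24.5%.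

**The feeds.** At mid-feed, half of the dosed charge is in, so the ratio reads about 0.411 in spring and 1.65 in winter. I rank spring over autumn over winter, and I put no figure of my own on dawn.

**The forecast.** It names spring: 24.6% autumn, 18.5% winter, 28.2% spring, 18.3% dawn. For spring its ground is “because delayed reagent lets it build”.

**The flasks.** They give 25.3% autumn, 18.6% winter, 28.6% spring and 18.4% dawn, so spring leads by 3.3 percentage points over autumn. The forecast stands, and of these set-ups dosing reagent gives the most open intermediate at 40.0 min.

**Next flask.** A neighbour of spring is charged with 0.16 M of reagent, 3.20 equiv, with the other charges and the time held. Its drain ratio is 3.29, and at mid-feed 1.65, above one, so reckoned at the charges the top pace of take stands above forward opening. At 40.0 min that neighbour holds open intermediate at 7.89%, against 28.6% in spring, with target at 26.7% and catalyst intermediate at 24.3% of the second catalyst.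

The numbers of this flask were chosen freely; the run is a simulation.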